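**Plan**

- Retrosynthesis: after the protecting groups are removed (two aryl O–Me bonds, one O–SiEt3 bond), the quinone ring is cut at C1–C2 and C3–C4. This leaves a phthaloylcobalt unit, derived from 3,6-dimethoxybenzocyclobutenedione, and a chiral terminal alkyne.
- The alkyne is cut at the ester C–O bond, at the C1'–C(alkyne) bond (asymmetric alkynylation of an enal) and at the C2'=C3' double bond (cross-metathesis). The dione is cut at its four-membered ring (aryne plus ketene acetal).
- Feature: in ring A (C1–C4, C4a, C8a) both carbonyl carbons C1 and C4 sit on the neighbouring carbons C8a and C4a of the dioxygenated benzene ring B, a symmetrical 1,2-diacylarene. The other two atoms, C2 (side chain) and C3 (H), are the two carbons of a terminal alkyne.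
- Forward: ring B is bought, a four-membered dione ring is fused to it and opened by cobalt, and ring A is closed last by alkyne insertion, which attaches the complete side chain in the same operation. Two deprotections finish the route.
- Stereochemistry: C1' (R) comes from a ligand-controlled zinc alkynylation, the acyl stereocentre (R) from purchased (R)-2-methylbutanoic acid, and the E-alkene from cross-metathesis. None of them is touched afterwards.

Key step: step 10

Assumption: the (S,S) enantiomer of the ProPhenol ligand is taken to direct alkynyl transfer to the Si face of enal 11, which gives the (R)-carbinol; the sense would be checked by Mosher ester analysis of 14, and the (R,R) ligand would be used if it proved opposite.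

**Route**

Step 1
Reactants: 1 2-bromo-1,4-dimethoxybenzene; 2 1,1-dimethoxyethene
Product: 5 3,6-dimethoxybenzocyclobutenone, via 3,6-dimethoxybenzyne 3 (not isolated), via dimethyl ketal 4 (not isolated)
Conditions: NaNH2 (3 equiv), 2 (2 equiv), THF, reflux; then 1 M aq. HCl, THF, rt
Reagents that add atoms: water, O
Why: NaNH2 eliminates HBr from 1 to give the symmetrical aryne 3, which undergoes the established stepwise [2+2] cycloaddition with the electron-rich ketene acetal 2 (only one orientation exists because the aryne is symmetrical), and the acidic work-up hydrolyses ketal 4 to the benzocyclobutenone.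

Step 2
Reactants: 5 3,6-dimethoxybenzocyclobutenone
Product: 6 2,2-dibromo-3,6-dimethoxybenzocyclobutenone (8,8-dibromo-2,5-dimethoxybicyclo[4.2.0]octa-1,3,5-trien-7-one)
Conditions: NBS (2.2 equiv), (PhCO2)2 (cat.), CCl4, reflux, hν
Reagents that add atoms: N-bromosuccinimide, O=C1CCC(=O)N1Br
Why: Wohl–Ziegler radical bromination should occur twice at the only sp3 C–H position, which is benzylic and α to the carbonyl, while the non-polar radical conditions disfavour electrophilic bromination of the dimethoxyarene.

Step 3
Reactants: 6 2,2-dibromo-3,6-dimethoxybenzocyclobutenone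
Product: 7 3,6-dimethoxybenzocyclobutene-1,2-dione
Conditions: 50% aq. H2SO4, 50–60 °C
Reagents that add atoms: water, O
Why: Acid-mediated hydrolysis of the benzylic gem-dibromide unmasks the second carbonyl, the standard passage from benzocyclobutenones to benzocyclobutenediones, and the aryl methyl ethers should be stable to aqueous sulfuric acid at this temperature.

Step 4
Reactants: 8 2-methylbut-3-en-2-ol; 9 (E)-but-2-enal (crotonaldehyde)
Product: 10 (E)-4-hydroxy-4-methylpent-2-enal
Conditions: 9 (5 equiv), second-generation Hoveyda–Grubbs catalyst [(H2IMes)Cl2Ru(=CH–C6H4-2-OiPr)] (3 mol %), CH2Cl2, 40 °C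
Reagents that add atoms: none
Why: Olefin cross-metathesis of an unprotected tertiary allylic alcohol with an enal is well established, crotonaldehyde acting as a non-volatile acrolein equivalent (propene is lost) and the E-enal forming under thermodynamic control.

Step 5
Reactants: 10 (E)-4-hydroxy-4-methylpent-2-enal
Product: 11 (E)-4-methyl-4-(triethylsilyloxy)pent-2-enal
Conditions: Et3SiOTf, 2,6-lutidine, CH2Cl2, −78 °C
Reagents that add atoms: triethylsilyl trifluoromethanesulfonate, CC[Si](CC)(CC)OS(=O)(=O)C(F)(F)F
Why: A silyl triflate with a hindered pyridine base silylates tertiary alcohols at low temperature, and the enal has no γ-hydrogen, so silyl dienol ether formation cannot compete.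

Step 6
Reactants: 11 (E)-4-methyl-4-(triethylsilyloxy)pent-2-enal; 12 ethynyltrimethylsilane
Product: 14 (3R,4E)-6-methyl-6-(triethylsilyloxy)-1-(trimethylsilyl)hept-4-en-1-yn-3-ol, via methylzinc acetylide 13 (not isolated)
Conditions: 12 (3 equiv), Me2Zn (3 equiv), (S,S)-ProPhenol [2,6-bis{[(S)-2-(hydroxydiphenylmethyl)pyrrolidin-1-yl]methyl}-4-methylphenol] (10 mol %), Ph3P=O (20 mol %), toluene, 0–4 °C; aq. NH4Cl
Reagents that add atoms: none
Why: In the zinc–ProPhenol asymmetric alkynylation the dinuclear zinc complex formed from the ligand and Me2Zn holds the zinc acetylide of 12 and the aldehyde of 11 on neighbouring zinc atoms and should transfer the alkynyl group to the Si face, setting the (R)-carbinol, non-enolisable α,β-unsaturated aldehydes being the preferred substrates of this reaction.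

Step 7
Reactants: 14 (3R,4E)-6-methyl-6-(triethylsilyloxy)-1-(trimethylsilyl)hept-4-en-1-yn-3-ol
Product: 15 (3R,4E)-6-methyl-6-(triethylsilyloxy)hept-4-en-1-yn-3-ol
Conditions: K2CO3 (0.3 equiv), MeOH, 0 °C
Reagents that add atoms: none
Why: Methoxide-mediated protodesilylation cleaves the C(sp)–Si bond selectively, the tertiary triethylsilyl ether being stable to K2CO3 in methanol and the carbinol centre not being involved.

Step 8
Reactants: 15 (3R,4E)-6-methyl-6-(triethylsilyloxy)hept-4-en-1-yn-3-ol; 16 (R)-2-methylbutanoic acid
Product: 17 (3R,4E)-6-methyl-6-(triethylsilyloxy)hept-4-en-1-yn-3-yl (2R)-2-methylbutanoate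
Conditions: 16 (1.3 equiv), DCC, DMAP (0.1 equiv), CH2Cl2, 0 °C to rt
Reagents that add atoms: none
Why: Steglich esterification acylates the secondary propargylic alcohol with retention (its C–O bond is not broken), and the α-stereocentre of the non-activated aliphatic acid should not epimerise under carbodiimide/DMAP conditions at 0 °C because no ketene pathway is open.

Step 9
Reactants: 7 3,6-dimethoxybenzocyclobutene-1,2-dione
Product: 19 chloro(dimethylglyoxime)(pyridine)(3,6-dimethoxyphthaloyl)cobalt, via bis(triphenylphosphine) phthaloylcobalt chloride 18 (not isolated)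
Conditions: ClCo(PPh3)3 (1.05 equiv), PhCl, 50 °C, Ar; then dimethylglyoxime, pyridine, rt; precipitation and washing free of PPh3
Reagents that add atoms: chlorotris(triphenylphosphine)cobalt ClCo(PPh3)3, Cl[Co-3]([P+](c1ccccc1)(c1ccccc1)c1ccccc1)([P+](c1ccccc1)(c1ccccc1)c1ccccc1)[P+](c1ccccc1)(c1ccccc1)c1ccccc1; dimethylglyoxime, CC(=NO)C(C)=NO; pyridine, c1ccncc1
Why: Oxidative addition of monovalent cobalt into the strained C(O)–C(O) bond of the four-membered dione gives the five-membered phthaloylcobalt metallacycle 18 (trivalent cobalt), and the known exchange of both phosphines for dimethylglyoxime and pyridine gives the air-stable octahedral complex 19, which can be separated from triphenylphosphine before the quinone is made.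

Step 10
Reactants: 19 chloro(dimethylglyoxime)(pyridine)(3,6-dimethoxyphthaloyl)cobalt; 17 (3R,4E)-6-methyl-6-(triethylsilyloxy)hept-4-en-1-yn-3-yl (2R)-2-methylbutanoate
Product: 20 (1R,2E)-1-(5,8-dimethoxy-1,4-dioxo-1,4-dihydronaphthalen-2-yl)-4-methyl-4-(triethylsilyloxy)pent-2-en-1-yl (2R)-2-methylbutanoate
Conditions: 19 (1.2 equiv), CoCl2·6H2O (1 equiv), MeCN, 75 °C, N2
Reagents that add atoms: none
Why: CoCl2 acts as a Lewis acid that loosens chloride (or pyridine) on the coordinatively saturated trivalent cobalt centre of 19, so the terminal alkyne of 17 can bind; migratory insertion into one cobalt–acyl bond then expands the five-membered cobaltacycle to a seven-membered acyl(vinyl)cobalt species (first C–C bond), and reductive elimination of the vinyl and the remaining acyl ligand forms the second C–C bond and releases monovalent cobalt. The closest known reaction type is the alkyne annulation of phthaloylcobalt complexes to 1,4-naphthoquinones, applied here to a terminal propargylic ester. Ring A closes by C–C reductive elimination from the seven-membered metallacycle, formally a [4+2] union of the 1,2-diacylarene with the two alkyne carbons (C1–C2 and C3–C4), and it is formed directly at the quinone oxidation level. No stereocentre is created, and the propargylic carbon of 17 should keep its configuration because the medium is neither basic nor strongly ionising. The step needs chemoselectivity for the alkyne over the E-alkene, which does not insert into the acyl–cobalt bond, and tolerance of the allylic-propargylic ester and the silyl ether, for which the weak hydrated Lewis acid CoCl2·6H2O is chosen. Regiochemistry does not arise, since the two acyl carbons of 19 are equivalent and a terminal alkyne can then give only the 2-substituted quinone.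

Step 11
Reactants: 20 (1R,2E)-1-(5,8-dimethoxy-1,4-dioxo-1,4-dihydronaphthalen-2-yl)-4-methyl-4-(triethylsilyloxy)pent-2-en-1-yl (2R)-2-methylbutanoate
Product: 21 (1R,2E)-1-(5,8-dimethoxy-1,4-dioxo-1,4-dihydronaphthalen-2-yl)-4-hydroxy-4-methylpent-2-en-1-yl (2R)-2-methylbutanoate
Conditions: HF·pyridine, pyridine, THF, 0 °C to rt
Reagents that add atoms: none
Why: Fluoride-mediated cleavage of the triethylsilyl ether under buffered, non-basic conditions should leave the quinone, the ester and both allylic C–O bonds untouched.

Step 12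
Reactants: 21 (1R,2E)-1-(5,8-dimethoxy-1,4-dioxo-1,4-dihydronaphthalen-2-yl)-4-hydroxy-4-methylpent-2-en-1-yl (2R)-2-methylbutanoate
Product: 23 (1R,2E)-1-(5,8-dihydroxy-1,4-dioxo-1,4-dihydronaphthalen-2-yl)-4-hydroxy-4-methylpent-2-en-1-yl (2R)-2-methylbutanoate, via naphthodiquinone 22 (not isolated)
Conditions: AgO (4 equiv), 6 M HNO3, acetone, 0 °C, 5–10 min; then aq. Na2S2O4 (1.1 equiv), EtOAc, 0 °C, brief exposure to air
Reagents that add atoms: water, O
Why: Oxidative demethylation with AgO in HNO3 (electron transfer from the dimethoxy ring, ipso attack of water, loss of methanol) gives naphthodiquinone 22, whose two-electron reduction by dithionite should stop at the hydrogen-bonded naphthazarin, the short contact time at 0 °C sparing the ester, the alkene and the tertiary alcohol, and neither stereocentre being involved.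

**Compound list**

1 | 2-bromo-1,4-dimethoxybenzene | COc1ccc(OC)c(Br)c1 | starting material
2 | 1,1-dimethoxyethene | C=C(OC)OC | starting material
3 | 3,6-dimethoxybenzyne | COC1=CC=C(OC)C#C1 | intermediate
4 | 2,5,7,7-tetramethoxybicyclo[4.2.0]octa-1,3,5-triene (dimethyl ketal of 5) | COc1ccc(OC)c2c1CC2(OC)OC | intermediate
5 | 3,6-dimethoxybenzocyclobutenone (2,5-dimethoxybicyclo[4.2.0]octa-1,3,5-trien-7-one) | COc1ccc(OC)c2c1CC2=O | intermediate
6 | 2,2-dibromo-3,6-dimethoxybenzocyclobutenone | COc1ccc(OC)c2c1C(Br)(Br)C2=O | intermediate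
7 | 3,6-dimethoxybenzocyclobutene-1,2-dione | COc1ccc(OC)c2c1C(=O)C2=O | intermediate
8 | 2-methylbut-3-en-2-ol | C=CC(C)(C)O | starting material
9 | (E)-but-2-enal | C/C=C/C=O | starting material
10 | (E)-4-hydroxy-4-methylpent-2-enal | O=C/C=C/C(C)(C)O | intermediate
11 | (E)-4-methyl-4-(triethylsilyloxy)pent-2-enal | O=C/C=C/C(C)(C)O[Si](CC)(CC)CC | intermediate
12 | ethynyltrimethylsilane | C#C[Si](C)(C)C | starting material
13 | methyl[(trimethylsilyl)ethynyl]zinc | C[Zn]C#C[Si](C)(C)C | intermediate
14 | (3R,4E)-6-methyl-6-(triethylsilyloxy)-1-(trimethylsilyl)hept-4-en-1-yn-3-ol | C[Si](C)(C)C#C[C@H](O)/C=C/C(C)(C)O[Si](CC)(CC)CC | intermediate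
15 | (3R,4E)-6-methyl-6-(triethylsilyloxy)hept-4-en-1-yn-3-ol | C#C[C@H](O)/C=C/C(C)(C)O[Si](CC)(CC)CC | intermediate
16 | (R)-2-methylbutanoic acid | CC[C@@H](C)C(=O)O | starting material
17 | (3R,4E)-6-methyl-6-(triethylsilyloxy)hept-4-en-1-yn-3-yl (2R)-2-methylbutanoate | CC[C@@H](C)C(=O)O[C@H](/C=C/C(C)(C)O[Si](CC)(CC)CC)C#C | intermediate
18 | chloro(3,6-dimethoxyphthaloyl)bis(triphenylphosphine)cobalt (trivalent cobalt, five-membered cobaltacycle) | COc1ccc(OC)c2c1C(=O)[Co-2](Cl)([P+](c1ccccc1)(c1ccccc1)c1ccccc1)([P+](c1ccccc1)(c1ccccc1)c1ccccc1)C2=O | intermediate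
19 | chloro(dimethylglyoxime)(pyridine)(3,6-dimethoxyphthaloyl)cobalt (trivalent cobalt, octahedral) | COc1ccc(OC)c2c1C(=O)[Co-3]1(Cl)([n+]3ccccc3)([N+](O)=C(C)C(C)=[N+]1O)C2=O | intermediate
20 | (1R,2E)-1-(5,8-dimethoxy-1,4-dioxo-1,4-dihydronaphthalen-2-yl)-4-methyl-4-(triethylsilyloxy)pent-2-en-1-yl (2R)-2-methylbutanoate | CC[C@@H](C)C(=O)O[C@H](/C=C/C(C)(C)O[Si](CC)(CC)CC)C1=CC(=O)c2c(OC)ccc(OC)c2C1=O | intermediate
21 | (1R,2E)-1-(5,8-dimethoxy-1,4-dioxo-1,4-dihydronaphthalen-2-yl)-4-hydroxy-4-methylpent-2-en-1-yl (2R)-2-methylbutanoate | CC[C@@H](C)C(=O)O[C@H](/C=C/C(C)(C)O)C1=CC(=O)c2c(OC)ccc(OC)c2C1=O | intermediate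
22 | (1R,2E)-4-hydroxy-4-methyl-1-(1,4,5,8-tetraoxo-1,4,5,8-tetrahydronaphthalen-2-yl)pent-2-en-1-yl (2R)-2-methylbutanoate | CC[C@@H](C)C(=O)O[C@H](/C=C/C(C)(C)O)C1=CC(=O)C2=C(C1=O)C(=O)C=CC2=O | intermediate
23 | (1R,2E)-1-(5,8-dihydroxy-1,4-dioxo-1,4-dihydronaphthalen-2-yl)-4-hydroxy-4-methylpent-2-en-1-yl (2R)-2-methylbutanoate | CC[C@@H](C)C(=O)O[C@H](/C=C/C(C)(C)O)C1=CC(=O)c2c(O)ccc(O)c2C1=O | target

**Step count**

Total: 12 steps. Longest linear sequence: 8 steps (steps 4, 5, 6, 7, 8, 10, 11, 12, from 2-methylbut-3-en-2-ol). The arene branch (steps 1, 2, 3, 9) joins at step 10.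

**Steps most likely to fail**

Step 10. The Lewis acid may ionise or rearrange the doubly activated (allylic and propargylic) ester, or cobalt may oligomerise the terminal alkyne faster than it inserts into the cobalt–acyl bond. The fallback builds the same quinone ring from dione 7 by the thermal hydroxycyclobutenone ring expansion (Moore rearrangement), with the ester introduced afterwards.
- It sets out from alcohol 15, which would be silylated (Et3SiCl, imidazole, DMF) to the bis(triethylsilyl) ether F1.
- Deprotonation with n-BuLi (THF, −78 °C) gives its lithium acetylide F2, which should add once to the symmetrical dione 7 to give the alkynyl hydroxybenzocyclobutenone F3. F3 is a mixture at the new carbinol carbon, which disappears in the next operation.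
- Heating F3 in p-xylene at 140 °C (electrocyclic opening to the vinylketene, closure onto the alkyne, hydrogen transfer) should give the quinone bis(silyl ether) F4.
- HF·pyridine then gives the quinone diol F5. Steglich esterification with 16, which discriminates the secondary from the tertiary hydroxyl, brings the route back at 21.

Step 12. The tertiary allylic alcohol may ionise in 6 M HNO3 (loss of water, allylic transposition or diene formation), or over-reduction to the leuco naphthazarin may expel the carboxylate. The fallback avoids strong acid by moving the quinone to the other ring.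
- It sets out from 21, whose reductive acetylation (Zn dust, Ac2O, NaOAc, rt) would give the diacetoxy dimethoxynaphthalene F6.
- (NH4)2Ce(NO3)6 in aqueous MeCN at 0 °C oxidises only the electron-rich dimethoxy ring and should give the diacetoxy naphthoquinone F7, in which the side chain now sits on the aromatic ring.
- Cleavage of the two aryl acetates with NH4OAc in aqueous MeOH, which leaves the hindered secondary alkyl ester alone, gives the 6-substituted naphthazarin. Fast proton transfer between the peri hydroxyls and carbonyls makes this the same compound as 23, where the fallback rejoins the route.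

Step 6. Enantiofacial discrimination in alkynyl transfer to the γ-silyloxy enal may be insufficient or reversed. The fallback sets the carbinol centre by reagent-controlled ketone reduction.
- It sets out from 11 and 12. Lithium (trimethylsilyl)acetylide F8 (from 12 and n-BuLi, THF, −78 °C) adds to 11 to give the racemic propargylic alcohol F9.
- MnO2 in CH2Cl2 oxidises F9 to the cross-conjugated ynone F10.
- Midland reduction with (R)-Alpine-Borane (B-isopinocampheyl-9-borabicyclo[3.3.1]nonane from (+)-α-pinene, THF, rt) should give 14, where the fallback rejoins the route. The alkynyl group takes the small-substituent position, as in the reduction of oct-1-yn-3-one to (R)-oct-1-yn-3-ol.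

**Further compounds**

F1 | step 10 | (3R,4E)-6-methyl-3,6-bis(triethylsilyloxy)hept-4-en-1-yne | C#C[C@H](O[Si](CC)(CC)CC)/C=C/C(C)(C)O[Si](CC)(CC)CC
F2 | step 10 | lithium acetylide of F1 | [Li]C#C[C@H](O[Si](CC)(CC)CC)/C=C/C(C)(C)O[Si](CC)(CC)CC
F3 | step 10 | 8-hydroxy-2,5-dimethoxy-8-[(3R,4E)-6-methyl-3,6-bis(triethylsilyloxy)hept-4-en-1-yn-1-yl]bicyclo[4.2.0]octa-1,3,5-trien-7-one (both C8 epimers) | COc1ccc(OC)c2c1C(=O)C2(O)C#C[C@H](O[Si](CC)(CC)CC)/C=C/C(C)(C)O[Si](CC)(CC)CC
F4 | step 10 | 5,8-dimethoxy-2-[(1R,2E)-4-methyl-1,4-bis(triethylsilyloxy)pent-2-en-1-yl]naphthalene-1,4-dione | CC[Si](CC)(CC)O[C@H](/C=C/C(C)(C)O[Si](CC)(CC)CC)C1=CC(=O)c2c(OC)ccc(OC)c2C1=O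
F5 | step 10 | 2-[(1R,2E)-1,4-dihydroxy-4-methylpent-2-en-1-yl]-5,8-dimethoxynaphthalene-1,4-dione | O[C@H](/C=C/C(C)(C)O)C1=CC(=O)c2c(OC)ccc(OC)c2C1=O
F6 | step 12 | (1R,2E)-1-(1,4-diacetoxy-5,8-dimethoxynaphthalen-2-yl)-4-hydroxy-4-methylpent-2-en-1-yl (2R)-2-methylbutanoate | CC[C@@H](C)C(=O)O[C@H](/C=C/C(C)(C)O)c1cc(OC(C)=O)c2c(OC)ccc(OC)c2c1OC(C)=O
F7 | step 12 | (1R,2E)-1-(1,4-diacetoxy-5,8-dioxo-5,8-dihydronaphthalen-2-yl)-4-hydroxy-4-methylpent-2-en-1-yl (2R)-2-methylbutanoate | CC[C@@H](C)C(=O)O[C@H](/C=C/C(C)(C)O)c1cc(OC(C)=O)c2C(=O)C=CC(=O)c2c1OC(C)=O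
F8 | step 6 | lithium (trimethylsilyl)acetylide | [Li]C#C[Si](C)(C)C
F9 | step 6 | racemic (E)-6-methyl-6-(triethylsilyloxy)-1-(trimethylsilyl)hept-4-en-1-yn-3-ol | C[Si](C)(C)C#CC(O)/C=C/C(C)(C)O[Si](CC)(CC)CC
F10 | step 6 | (E)-6-methyl-6-(triethylsilyloxy)-1-(trimethylsilyl)hept-4-en-1-yn-3-one | C[Si](C)(C)C#CC(=O)/C=C/C(C)(C)O[Si](CC)(CC)CC
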